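(The readings were generated by integration for an exercise.)

At 10.0 min, late in both runs, their means read substrate 35.0% and target 71.5%. Together these exceed the charge by 6.5 percentage points, while such a sum scatters by 2 points.

| flask | substrate | solid reagent | remark | time |
|---|---|---|---|---|
| north-west | 2 mM (in portions, 3) | 1.1 equiv | the very flask that is asked about, followed so far; portions every 12 s |  |
| north | 1 mM (in portions, 3) | 1.1 equiv | run made earlier; portions every 12 s |  |
| flask | 2.0 mM (in portions, 3) | 1.10 equiv | the portions of substrate follow each other after 12 s, the first at the start | 25 min |

| run | time / min | substrate / % | target / % |
|---|---|---|---|
| north-west | 0.500 | 96 | 7 |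
| north-west | 1.50 | 79 | 22 |
| north-west | 3.00 | 61 | 36 |
| north-west | 4.00 | 57 | 45 |
| north-west | 6.00 | 46 | 57 |
| north-west | 8.00 | 37 | 62 |
| north-west | 10.0 | 35 | 72 |
| north | 1.33 | 82 | 17 |
| north | 3.00 | 64 | 36 |
| north | 4.00 | 57 | 41 |
| north | 6.00 | 45 | 58 |
| north | 8.00 | 34 | 66 |
| north | 10.0 | 35 | 71 |

(each reading ± 2 percentage points)

- as a solid, counted per litre of solution: solid reagent
- the analysis behind the earlier runs scatters by 2 percentage points, standard deviation
- what may be going on: substrate + partner <-> target; solid reagent <-> partner
- at the start none of the solid reagent is in solution
- the reaction counts as stopped when no species that holds the substrate changes by six tenths of a point or more over the second half of the time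

1. at 25 min, what has stopped the reaction, if anything has (for what has run out or reacted, a solid counts together with what of it has only dissolved) (the partner has run out first / it is still moving / forward and back rates have come level / all of the substrate has reacted)
2. how much of the substrate has reacted by 25 min
3. how much target there is at 25 min, in percent of the substrate charged

The north run, at half the charge, reads much the same fractions (45% against 46% substrate at 6.00 min), so you may treat the partner as steady: pseudo-first-order in substrate. With a steady partner, a reversible step has a rate falling on a straight line against the fraction, and that line's zero is the end. So set the mean rate up to 3.00 min, and the mean rate from 6.00 min to 10.0 min, each at the middle fraction of its span, and extend the line.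

You can do this on independent readings. The means are substrate 62.5% and target 36.0% at 3.00 min, then 45.5% and 57.5% at 6.00 min. The substrate line extends to an estimated end of 29.4%. The target line extends to an estimated end of 83.6%.

They part: their sum overshoots the charge by 13 points, more than the late excess. The extension stretches the scatter of the readings, and I have no ground to prefer one series. So average what each says has reacted: 77.1%. Carry this as the level, the fraction of the charge standing as target when forward and back rates are equal. The two slopes average 0.212 /min, the rate at which the gap to the level shrinks exponentially.

So reckon the gap as the small correction to the level: 5.5 points at 12.5 min and 0.39 points at 25 min. I therefore expect 76.8% reacted, all of it target, and a last-stretch change of 5.1 points, which the stopping rule calls moving. The solid reagent, 1.10 equiv, exceeds the level.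

The forecast, reasoning that “The curves fit relaxation towards a plateau”, says it is still moving, with 81% reacted and 81% target, higher than my figure. The simulation gives it is still moving, with 75.4% reacted and 75.4% target.

    substrate + partner ⇌ target (K = 10000 /M, k = 9.59 /M/s)
    solid reagent ⇌ partner, rate k2*(cs2 - [partner]) while solid is left; crystals form when [partner] > cs2 (solubility = 0.310 mM, k = 0.636 /s)

In this flask the solid reagent fell from 83.2% of its charge at 0.400 min to 17.4% at 25.0 min, while the partner stood at 0.304 mM at 0.400 min and at 0.310 mM at 25.0 min. Target reached 50.6% at 5.00 min and 75.6% at 250 min, 1.5 points below the level. Level less gap gives 67.8% for the neighbour flask stopped at 10 min, and that flask holds 67.8% target.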